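**Stopping point.** If you charge 0.10 M of L on 10 mM of Q and wait 6.0 min, the question is how far this flask gets before its catalyst is lost; the gamma run is this same flask, followed so far.

in all of them: L 0.10 M; Q 10 mM

|  | remark | time |
|---|---|---|
| gamma | the very flask that is asked about, followed so far |  |
| flask |  | 6.0 min |

gamma run (percent of the L charged)

| time / min | Z / % | L / % | D / % | G / % |
|---|---|---|---|---|
| 0.250 | 7.7 | 80.7 | 0.1 | 9.4 |
| 0.417 | 6.6 | 74.4 | 1.5 | 13.0 |
| 0.667 | 6.5 | 67.1 | 3.9 | 18.9 |
| 1.00 | 4.8 | 61.8 | 3.1 | 24.0 |
| 2.00 | 3.0 | 43.6 | 13.8 | 29.6 |
| 3.00 | 0 | 35.9 | 23.5 | 29.5 |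

(readings scatter by 1 percentage point)

- on the list of suspects stand: L + Q -> Z; Z -> Q + G; G <-> D; Z -> J

* the species that holds most of what was charged as L, at 6.0 min (G / D / Z / L)
* the largest share itself, whichever of these holds it, in percent of the L charged

**Rounds per loss.** On the list of suspects, Q takes up L as Z, Z gives back Q and G, and Z can also leave the round as J, so each catalyst works until it is lost. Between the first and last gamma readings L fell by 45 percentage points while Z fell by 7.7 points, and their ratio, the L spent per Z lost, is 5.82, the turnover number, as a reading with wide scatter. Each catalyst also keeps one L as J, so once the catalyst charge stands as J my reckoning for this flask stops L near 31.8%, and with Z reading 0% at 3.00 min I take that stop for the state at 6.0 min. Taking off the 10.0% held as J leaves a pool of G and D of 58.2%. If I keep the split in the forecast's own figures, 44 of 66, about two parts D to one of G, D comes to 38.8%.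

**The forecast.** The forecast names D at 44%, between 37% and 50%, reckoning “so G+D is about 66%, L about 23%, and J about 10%”. Its D stands higher than mine, and the two reckonings part at L, with 23 in the forecast against my 31.8%.

**The result.** The flask gives D at 38.1%, with L at 29.1% and G at 22.8%, so the forecast's species stands and its share is 5.9 points too high.

    L + Q → Z (k = 122 L mol⁻¹ s⁻¹)
    Z → Q + G (k = 0.0701 s⁻¹)
    G ⇌ D (K = 2.41, k = 0.00625 s⁻¹)
    Z → J (k = 0.0113 s⁻¹)

**What happened.** In this flask Z stood at 6.63% of the L charged at 0.600 min and 1.32% at 3.00 min, and over that stretch L fell from 69.5% to 36.3%. From then to 6.00 min, G went from 30.4% to 22.8% while D rose from 23.3% to 38.1%. The Z left at that time, 0.178% of the L charged, is worth 1.04% of the L charged at the 5.82 rounds read before, and at 60.0 min L stands at 28.0%.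

**Second flask.** In a second flask, with the same L and the same 6.0 min but 0.025 M of Q, the same 5.82 rounds could spend 170% of the L charged, so on this reckoning L is the limiting reagent in that flask and about 58.7% of its catalyst should be lost. That flask computes to L 0%, J 55.5% of the catalyst charged, and D 57.4%.

(The runs were computed with constants of no real substance, and the scatter is random.)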